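**Strategy.** Everything rests on closing the eight-membered oxocine ring at the C–C bond between the O-bearing quaternary carbon C(CH3)2 and the neighbouring ring CH2. The feature exploited is that this quaternary carbon, attached to the 2'-oxygen of ring B, is a tertiary alpha-aryloxy centre. It is carried as a fibrate-type aryloxyisobutyric acid and unmasked by photoredox decarboxylation as a nucleophilic radical, which the twisted C2–C1' axis holds over a vinyl group on C3 of ring C. One operation (decarboxylation, 8-endo-trig cyclization, reduction and protonation) should convert the unprotected 3-vinylflavone acid into cyclointegrin.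

Key step: step 7

Remark: cyclointegrin has no stereocentre, so no step has to set configuration; compounds 1, 2 and 5 and the reagents named are taken as commercial.

**Step 1**
Reactants: 1 4-(benzyloxy)-2-hydroxybenzaldehyde; 2 tert-butyl 2-bromo-2-methylpropanoate
Product: 3 tert-butyl 2-[5-(benzyloxy)-2-formylphenoxy]-2-methylpropanoate
Conditions: 2 (2.5 equiv), Cs2CO3 (2 equiv), DMF, 70 °C
Reagents that add atoms: none
Why: O-alkylation of a phenoxide with an alpha-bromoisobutyrate (Williamson-type etherification as used for fibrates), the excess bromide covering its loss by elimination.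

**Step 2**
Reactants: 3 tert-butyl 2-[5-(benzyloxy)-2-formylphenoxy]-2-methylpropanoate
Product: 4 tert-butyl 2-[5-(benzyloxy)-2-ethynylphenoxy]-2-methylpropanoate
Conditions: dimethyl (1-diazo-2-oxopropyl)phosphonate (1.3 equiv), K2CO3 (2 equiv), MeOH, 0 °C to rt
Reagents that add atoms: dimethyl (1-diazo-2-oxopropyl)phosphonate, COP(=O)(OC)C(=[N+]=[N-])C(C)=O
Why: Ohira–Bestmann variant of the Seyferth–Gilbert homologation turns the aryl aldehyde into the terminal alkyne under mild base that leaves the tert-butyl ester and the benzyl ether untouched.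

**Step 3**
Reactants: 4 tert-butyl 2-[5-(benzyloxy)-2-ethynylphenoxy]-2-methylpropanoate; 5 2,4,6-trimethoxybenzoyl chloride
Product: 6 tert-butyl 2-{5-(benzyloxy)-2-[3-oxo-3-(2,4,6-trimethoxyphenyl)prop-1-yn-1-yl]phenoxy}-2-methylpropanoate
Conditions: PdCl2(PPh3)2 (2 mol %), CuI (4 mol %), Et3N (1.5 equiv), THF, rt
Reagents that add atoms: none
Why: Acyl Sonogashira coupling of an aroyl chloride with a terminal alkyne gives the aryl ynone directly, without base-sensitive or nucleophile-sensitive intermediates.

**Step 4**
Reactants: 6 tert-butyl 2-{5-(benzyloxy)-2-[3-oxo-3-(2,4,6-trimethoxyphenyl)prop-1-yn-1-yl]phenoxy}-2-methylpropanoate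
Product: 7 tert-butyl 2-[5-(benzyloxy)-2-(3-iodo-5,7-dimethoxy-4-oxo-4H-chromen-2-yl)phenoxy]-2-methylpropanoate
Conditions: ICl (1.2 equiv), CH2Cl2, −78 °C; aq. Na2S2O3
Reagents that add atoms: iodine monochloride, ClI
Why: ICl-induced 6-endo-dig iodocyclization of an ortho-methoxyaryl ynone, in which an ortho-methoxy oxygen attacks the iodonium-activated alkyne at the carbon remote from the carbonyl and chloride demethylates the oxonium ion; the two equivalent ortho-methoxy groups make the closure unambiguous and place iodine at C3.

**Step 5**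
Reactants: 7 tert-butyl 2-[5-(benzyloxy)-2-(3-iodo-5,7-dimethoxy-4-oxo-4H-chromen-2-yl)phenoxy]-2-methylpropanoate
Product: 8 2-[5-hydroxy-2-(5-hydroxy-3-iodo-7-methoxy-4-oxo-4H-chromen-2-yl)phenoxy]-2-methylpropanoic acid
Conditions: BCl3 (1 M in CH2Cl2, 6 equiv), pentamethylbenzene (3 equiv), CH2Cl2, −78 °C to rt; then MeOH, aq. HCl
Reagents that add atoms: none
Why: Lewis-acid dealkylation in which BCl3 cleaves the benzyl ether (cation trapped by pentamethylbenzene), the tert-butyl ester and, through chelation to the C4 carbonyl, only the peri 5-methoxy group, while the unchelated 7-methoxy group and the tertiary aryl ether (its ionization would place a cation next to the carboxyl group) should persist.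

**Step 6**
Reactants: 8 2-[5-hydroxy-2-(5-hydroxy-3-iodo-7-methoxy-4-oxo-4H-chromen-2-yl)phenoxy]-2-methylpropanoic acid
Product: 9 2-[5-hydroxy-2-(5-hydroxy-7-methoxy-4-oxo-3-vinyl-4H-chromen-2-yl)phenoxy]-2-methylpropanoic acid
Conditions: potassium vinyltrifluoroborate (1.5 equiv), PdCl2(dppf) (5 mol %), Cs2CO3 (5 equiv), THF/H2O 9:1, 70 °C; aq. HCl work-up
Reagents that add atoms: potassium vinyltrifluoroborate, C=C[B-](F)(F)F.[K+]
Why: Suzuki–Miyaura vinylation of the 3-iodochromone, a coupling that tolerates free phenols and a free carboxylic acid as their salts in aqueous base.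

**Step 7**
Reactants: 9 2-[5-hydroxy-2-(5-hydroxy-7-methoxy-4-oxo-3-vinyl-4H-chromen-2-yl)phenoxy]-2-methylpropanoic acid
Product: 12 cyclointegrin, via tertiary alpha-aryloxyalkyl radical 10 (not isolated), via cyclized allylic radical 11 (not isolated)
Conditions: [Ir(dF(CF3)ppy)2(dtbbpy)]PF6 (2 mol %), K2HPO4 (0.3 equiv), degassed DMSO (2 mM), 450 nm LEDs, rt
Reagents that add atoms: none
Why: Photoexcited [Ir(dF(CF3)ppy)2(dtbbpy)]PF6 oxidizes the carboxylate of 9, loss of CO2 gives the nucleophilic tertiary alpha-aryloxy radical 10, this adds to the terminal CH2 of the 3-vinyl group to give the allylic radical 11 (spin shared between the CH next to C3 and C2 of ring C), and 11 is reduced by the divalent iridium complex and protonated by a further molecule of acid 9, so that the base is needed only in catalytic amount. The closest known reaction type is the photoredox decarboxylative Giese-type hydroalkylation of conjugated alkenes, here run intramolecularly, in line with known 8-endo-trig cyclizations of alpha-oxygenated carbon radicals onto aryl-conjugated alkenes. The dihydrooxocine ring closes in the 8-endo-trig mode and no stereocentre is formed, the target being achiral. The step needs attack at the vinyl terminus in preference to 5-exo attack at C2 or 6-endo attack at C3 of ring C: both ring carbons are fully substituted, C2 is a donor-substituted and poorly accepting Michael terminus, and a bond from the tertiary radical to either would join two fully substituted carbons, whereas the vinyl CH2 is unhindered and lies under the 2'-O–C(CH3)2 group because the C2–C1' axis is twisted. It also needs cyclization to outrun quenching of radical 10, which high dilution and the absence of any added hydrogen-atom donor should secure, and oxidation of the carboxylate in preference to the phenols, which the substoichiometric base (the phenols stay protonated, the 5-OH hydrogen-bonded to C4=O) should secure. Protonation at the CH next to C3 restores the aromatic 4-pyranone directly, and an isomer protonated at C2 would be equilibrated to it by the base present.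

**Compound list**
1 | 4-(benzyloxy)-2-hydroxybenzaldehyde | O=Cc1ccc(OCc2ccccc2)cc1O | starting material
2 | tert-butyl 2-bromo-2-methylpropanoate | CC(C)(Br)C(=O)OC(C)(C)C | starting material
3 | tert-butyl 2-[5-(benzyloxy)-2-formylphenoxy]-2-methylpropanoate | O=Cc1ccc(OCc2ccccc2)cc1OC(C)(C)C(=O)OC(C)(C)C | intermediate
4 | tert-butyl 2-[5-(benzyloxy)-2-ethynylphenoxy]-2-methylpropanoate | C#Cc1ccc(OCc2ccccc2)cc1OC(C)(C)C(=O)OC(C)(C)C | intermediate
5 | 2,4,6-trimethoxybenzoyl chloride | COc1cc(OC)c(C(=O)Cl)c(OC)c1 | starting material
6 | tert-butyl 2-{5-(benzyloxy)-2-[3-oxo-3-(2,4,6-trimethoxyphenyl)prop-1-yn-1-yl]phenoxy}-2-methylpropanoate | COc1cc(OC)c(C(=O)C#Cc2ccc(OCc3ccccc3)cc2OC(C)(C)C(=O)OC(C)(C)C)c(OC)c1 | intermediate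
7 | tert-butyl 2-[5-(benzyloxy)-2-(3-iodo-5,7-dimethoxy-4-oxo-4H-chromen-2-yl)phenoxy]-2-methylpropanoate | COc1cc(OC)c2c(=O)c(I)c(-c3ccc(OCc4ccccc4)cc3OC(C)(C)C(=O)OC(C)(C)C)oc2c1 | intermediate
8 | 2-[5-hydroxy-2-(5-hydroxy-3-iodo-7-methoxy-4-oxo-4H-chromen-2-yl)phenoxy]-2-methylpropanoic acid | COc1cc(O)c2c(=O)c(I)c(-c3ccc(O)cc3OC(C)(C)C(=O)O)oc2c1 | intermediate
9 | 2-[5-hydroxy-2-(5-hydroxy-7-methoxy-4-oxo-3-vinyl-4H-chromen-2-yl)phenoxy]-2-methylpropanoic acid | COc1cc(O)c2c(=O)c(C=C)c(-c3ccc(O)cc3OC(C)(C)C(=O)O)oc2c1 | intermediate
10 | tertiary alpha-aryloxyalkyl radical formed from 9 by loss of CO2 (radical centre on the O-bearing C(CH3)2 carbon) | COc1cc(O)c2c(=O)c(C=C)c(-c3ccc(O)cc3O[C](C)C)oc2c1 | intermediate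
11 | cyclized allylic radical (oxocine ring closed, radical centre on the CH attached to C3) | COc1cc(O)c2c(=O)c3c(oc2c1)-c1ccc(O)cc1OC(C)(C)C[CH]3 | intermediate
12 | cyclointegrin | COc1cc(O)c2c(=O)c3c(oc2c1)-c1ccc(O)cc1OC(C)(C)CC3 | target

**Total step count:** 7
**Longest linear sequence:** 7 steps (from 1)

**Steps most likely to fail**

Step 7 (key step). The tertiary radical may be consumed before it closes the ring, either by hydrogen abstraction or by attack on C2 of ring C. The allylic radical may be reduced too slowly by the divalent iridium complex, or oxidation of a phenol may compete with oxidation of the carboxylate. The fallback sets out from 9 and comes back at 12, and it changes the radical manifold from oxidative to reductive. Acid 9 would be esterified with N-hydroxyphthalimide (N,N'-diisopropylcarbodiimide, THF, 0 °C to rt) to the 1,3-dioxoisoindolin-2-yl ester of 9 F1. F1 would then be irradiated (blue LEDs) with Ru(bpy)3(PF6)2 (1 mol %) and Hantzsch ester (diethyl 2,6-dimethyl-1,4-dihydropyridine-3,5-dicarboxylate, 1.5 equiv) in CH2Cl2 at 2 mM. Reductive fragmentation of the redox-active ester should give the same radical 10 under non-oxidizing conditions, and radical 11 would be terminated by hydrogen-atom transfer from the dihydropyridine instead of by electron transfer. This fallback does not remove the risk of attack at C2.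

Step 4. Electrophilic iodination of the electron-rich trimethoxyphenyl ring or of the resorcinol-type ring may compete with iodocyclization and lead to over-iodination. The fallback sets out from 3 and comes back at 7, and it introduces the iodine by deprotonation instead of by electrophilic attack. Claisen–Schmidt condensation of 3 with 1-(2-hydroxy-4,6-dimethoxyphenyl)ethanone (KOH, EtOH, rt) should give the (E)-2'-hydroxychalcone F2. Oxidative cyclization (I2, 5 mol %, DMSO, 110 °C) should give tert-butyl 2-[5-(benzyloxy)-2-(5,7-dimethoxy-4-oxo-4H-chromen-2-yl)phenoxy]-2-methylpropanoate F3. Lithiation of F3 at C3 with lithium diisopropylamide (THF, −78 °C) and an I2 quench should give 7.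

Step 3. Acylation may be slow because the aroyl chloride is hindered on both sides and electron-rich, so that alkyne homocoupling or decarbonylation takes over. The fallback sets out from 4 and comes back at 6, and it replaces the palladium acylation by 1,2-addition and oxidation. Alkyne 4 would be deprotonated with lithium diisopropylamide (THF, −78 °C) and added to 2,4,6-trimethoxybenzaldehyde to give the racemic propargylic alcohol tert-butyl 2-{5-(benzyloxy)-2-[3-hydroxy-3-(2,4,6-trimethoxyphenyl)prop-1-yn-1-yl]phenoxy}-2-methylpropanoate F4. F4 would be oxidized at once with MnO2 (CH2Cl2, rt) to 6.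

**Further compounds**
F1 | step 7 | 1,3-dioxoisoindolin-2-yl 2-[5-hydroxy-2-(5-hydroxy-7-methoxy-4-oxo-3-vinyl-4H-chromen-2-yl)phenoxy]-2-methylpropanoate | COc1cc(O)c2c(=O)c(C=C)c(-c3ccc(O)cc3OC(C)(C)C(=O)ON3C(=O)c4ccccc4C3=O)oc2c1
F2 | step 4 | tert-butyl 2-{5-(benzyloxy)-2-[(E)-3-(2-hydroxy-4,6-dimethoxyphenyl)-3-oxoprop-1-en-1-yl]phenoxy}-2-methylpropanoate | COc1cc(O)c(C(=O)/C=C/c2ccc(OCc3ccccc3)cc2OC(C)(C)C(=O)OC(C)(C)C)c(OC)c1
F3 | step 4 | tert-butyl 2-[5-(benzyloxy)-2-(5,7-dimethoxy-4-oxo-4H-chromen-2-yl)phenoxy]-2-methylpropanoate | COc1cc(OC)c2c(=O)cc(-c3ccc(OCc4ccccc4)cc3OC(C)(C)C(=O)OC(C)(C)C)oc2c1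
F4 | step 3 | tert-butyl 2-{5-(benzyloxy)-2-[3-hydroxy-3-(2,4,6-trimethoxyphenyl)prop-1-yn-1-yl]phenoxy}-2-methylpropanoate (racemic) | COc1cc(OC)c(C(O)C#Cc2ccc(OCc3ccccc3)cc2OC(C)(C)C(=O)OC(C)(C)C)c(OC)c1
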